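The numbers of this flask stand for no real mixture; no experiment stands behind them.

The target is what you want from this flask. It forms in the first phase from substrate and from reagent leaking in out of the second phase, part of it moves into the second phase as product in the second phase, and in the first phase it decomposes.

    target ⇌ product in the second phase, rate k1*([target] - [product in the second phase]/K1) per volume of the first phase (K1 = 0.45, k1 = 0.00738 s⁻¹)
    substrate + target → side product (k2 = 0.00381 M⁻¹ s⁻¹)
    substrate + reagent in the reaction phase → target (k3 = 0.0504 M⁻¹ s⁻¹)
    reagent in the reaction phase ⇌ reagent in the second phase, rate k4*([reagent in the reaction phase] - [reagent in the second phase]/K4) per volume of the first phase (K4 = 2.03, k4 = 0.0172 s⁻¹)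
    target → decomposed product (k5 = 0.00406 s⁻¹)

| setting | noon | autumn | dusk |
|---|---|---|---|
| substrate | 0.10 M (fed, over 20 s) | 0.10 M (fed, over 20 s) | 0.10 M (fed, over 20 s) |
| reagent in the second phase | 0.0500 M | 0.100 M | 0.200 M |
| time | 4.0 min | 4.0 min | 4.0 min |
| volume of the second phase over the first | 0.50 | 0.50 | 0.50 |

- share of target in all that became target or decomposed product or side product for noon, autumn, dusk, in this order
- how the row runs (rises all the way / rises, then falls / falls, then rises / falls all the way / hardly changes)

- a species is counted by the substrate in it: one side product counts as two
- amounts and yields of target count product in the second phase too
- in the second phase: reagent in the second phase, product in the second phase; everything else is in the first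
- charges count per volume of the first phase; a concentration in a rate is the amount of a species over the volume of its own phase; every rate counts per litre of the first phase
- "hardly changes" means that all values lie within two and a half points (for a concentration: within two and a half percent of the largest)
- run time (noon): 4.0 min

Work with the fraction left, not the fraction made. With partition ratio K = 0.45 and volume ratio v = 0.50, the second phase holds K·v of target for each unit in the first, and there it is safe. The decay constant k = 0.00406 s⁻¹ therefore thins to the ageing constant κ, which is k divided by one plus K·v, the loss per second of target counted over both phases: 0.00331 s⁻¹.

Target exchange relaxes in 24.9 s and the reagent leak in 29.3 s, both shorter than the run of 4.0 min. So I take target as made evenly, with a typical age a of 2.00 min at the end. The fraction left is S = exp(−κa) = 67.2 %. The reagent charge does not enter S, so I expect a flat row, pulled below S by side product joining the denominator.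

The forecast gave 64.5 %, 64.3 % and 63.3 %, which hardly changes, reasoning that “More reagent forms target earlier, so it ages longer, but less side product nearly offsets this”. Its first value is lower than my S, and it parts the flasks where mine does not.

The simulation gives 64.6 %, 64.4 % and 63.6 %; the row hardly changes.

The share is a reading of age, and the hour of the reading is the main reason for its value: noon's share is 64.6 % at the asked time, and with that early hour taken away, the reading moved to 40.0 min, it is 1.81 %. In noon, the making of target reached its midpoint at 1.97 min, so the median target is 2.03 min old and κ gives 66.8 % left, while target over target plus decomposed product reads 68.1 %. Dusk's same ratio reads 66.1 %. Through κ, these readings give an age of 1.93 min for noon and 2.08 min for dusk.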